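Slowness first: Z comes through a slow last step here, and I ask what a slow dose of E costs on top of it.

    L + E ⇌ L.E (K1 = 71 M⁻¹, k1 = 0.61 M⁻¹ s⁻¹)
    L ⇌ Q (K2 = 0.33, k2 = 0.039 s⁻¹)
    E + L.E ⇌ E.L.E (K3 = 16 M⁻¹, k3 = 0.0017 M⁻¹ s⁻¹)
    L.E → Z (k4 = 0.047 s⁻¹)
    Q → X (k5 = 0.029 s⁻¹)

all flasks: L 0.31 M; time 50 s

| charge | E | remark |
|---|---|---|
| dawn | 0.620 M (fed, over 0.15 s) | the fed solution adds 0.20 times the starting volume |
| noon | 0.620 M (fed, over 0.40 s) | the fed solution adds 0.20 times the starting volume |
| summer | 0.620 M (fed, over 1.2 s) | the fed solution adds 0.20 times the starting volume |
| dusk | 0.620 M (fed, over 4.0 s) | the fed solution adds 0.20 times the starting volume |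
| autumn | 0.620 M (fed, over 12 s) | the fed solution adds 0.20 times the starting volume |

- charges are per starting volume, the dose included; the dosed solution carries all of it
- "hardly changes" means that all values lie within two and a half points (for a concentration: within two and a half percent of the largest)
- run time (dawn): 50 s

- amount of Z at the end, in percent of the L charged for dawn, noon, summer, dusk, autumn, in this order
- how the row runs (rises all the way / falls all the way / falls, then rises / rises, then falls / hardly changes)

**Two clocks.** L.E turns into Z with a half-life of 14.7 s. The forward capture of L in dawn, with the whole E charge counted as present at once, has a shorter half-life than that, 1.8 s. So I take the step to Z as the rate-limiting step. E is charged at twice the amount of L, which makes L the limiting reagent.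

**The puzzle.** The autumn dose lasts 80.0 times as long as the dawn dose, and its 12 s is longer than the dawn capture half-life. Yet I reckon its lateness costs 2.69% of the L charged. Those two numbers do not seem to go together.

**The end state.** L.E goes on to Z by the last step, so I ask what is still unconverted when the clock stops. L.E present from the start halves every half-life, and after 50 s a share of 9.54% is left.

**The price.** I treat later forming of L.E as a shift of its whole curve, so each second of delay takes away the last second of the run. In that last second, L.E converts at 0.047 s⁻¹ times the share still left. This gives 0.00448 s⁻¹, as a fraction of the L charged; I call it the price of lateness. A steady dose delivers E on average at half its length, 6.00 s in autumn, and those seconds are paid at the end of the curve, where the share left is 9.54%, so the price stands lower than 0.047 s⁻¹. That clears the puzzle. The leak of free L through Q to X is a separate loss, which I leave unreckoned.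

**The forecast.** The forecast gives 82.3%, 82.2%, 82%, 81.2% and 78.8%, so the row falls all the way. Its ground is this: “Longer doses delay capture, leaving less time for Z and letting more L leak through Q to X”. Its fall from dawn to autumn is 3.5 percentage points, more than my 2.69%, which counts lateness and no leak.

**The result.** The flasks give 81.6%, 81.4%, 80.9%, 79.3% and 75.1%, so the row falls all the way. At the end, autumn holds 15.4% of L.E against 12.4% in dawn, which is 3 points more. In dusk the average lateness of the E is 2.00 s, and at the price of 0.00448 s⁻¹ I reckon that at 0.896% of the L charged. The L.E standing at the end of dusk is more than that of dawn by 1 point.

All constants were drawn at random within sensible limits; what happens was integrated by code.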